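## Structural features

Rhoiptelol B is a diarylheptanoid whose C1–C7 chain is folded into an oxane by an ether oxygen between C1 and C5. C1 carries the guaiacyl ring, C3 a hydroxyl, and C5 the exocyclic carbinol C6, whose CH2 group (C7) bears the 4-hydroxyphenyl ring. The ring holds three stereocentres in a 1,3,5 pattern (C1 R, C3 S, C5 S): aryl and side chain are cis across the ring oxygen, both equatorial, and the C3 hydroxyl is trans to both, hence axial. The fourth centre, C6 (S), stands next to C5 and is syn (threo) to the ring oxygen. The C1–O bond is a para-oxygenated benzylic ether, so it can ionise in strong acid and can be hydrogenolysed; in any intermediate with a C2=C3 double bond it is allylic as well. The real difficulty is to fix the cis C1/C5 relation in absolute terms, to place oxygen on C3 only and on the axial side, and to set C6 against C5. The key step uses the fact that ring O–C5–C6 is an alkoxyacetic acid unit once C6 is at the acid level: an ester bond from the C6 carbonyl to the C2 oxygen gives a 1,4-dioxan-2-one (ester O, C6, C5, ring O, C1, C2) in which C2 is allylic to a C3=C4 vinyl group.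

## Logic of the disconnections

**26 ⇒ 25.** The two aryl O–CH2Ph bonds are cut last. Both phenols are masked by the same group, which survives base, hydride and peracid and leaves in one operation. The forward step must cleave the aryl benzyl ethers without hydrogenolysing the benzylic C1–O ring bond.

**25 ⇒ 24 ⇒ 23.** The C3–O bond and the C2–H bond are traced back through an epoxide to the C2=C3 alkene of 23. This alkene is what the sigmatropic step leaves behind, so no extra functional group is needed. The forward steps must put the epoxide oxygen on the face away from aryl and side chain and let hydride enter C2 axially.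

**23 ⇒ 22.** The C6–H bond is cut, turning the C6 stereocentre into a carbonyl next to C5. The forward reduction must run without chelation, so that the ring C5–O bond directs the hydride.

**22 ⇒ 18 + 19 (through 20 and 21).** The C6–C7 bond is cut. This separates the oxane, with C6 at the acid level, from a simple benzylic nucleophile, so the second aryl ring arrives in one step. The forward addition must stop at the ketone and must not epimerise C5.

**18 ⇒ 15 (through 17).** The amide C–N bond is cut; it serves only to control the single addition of step 6. Activation must avoid strong acid.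

**15 ⇒ 11 (through 14, 13 and 12).** This is the strategic step. The C4–C5 bond is cut and the ester bond between the C6 carbonyl and the C2 oxygen is re-formed. The oxane ring and the C5 stereocentre vanish, leaving a six-membered lactone with two adjacent oxygen-bearing centres (C1, C2). The forward step needs aryl and vinyl trans on 11 and an enolate that is silylated on oxygen at once.

**11 ⇒ 9 (through 10).** The lactone acyl–oxygen bond and the acetal on the C2 oxygen are cut. The forward step must free the C2 hydroxyl and close the ring without ionising the C1–O ether, which rules out strong acid.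

**9 ⇒ 7 + 8.** The ether O–CH2 bond is cut. Because only the C1 hydroxyl of 7 is free, alkylation cannot go to the wrong oxygen. The free acid 8 is used so that no ester has to be cleaved by acid later.

**7 ⇒ 1 + 2 (with 3, through 4, 5 and 6).** The C1–C2 bond is cut. One reagent-controlled addition makes both stereocentres and delivers the two oxygens already differentiated. The forward step must be syn-selective and must attack the Re face of 1.

## Other disconnections considered

**Alternative 1:** The cut is C2–C3, with C1 held as a lactone carbonyl so that the ring is closed through the C5 oxygen before the guaiacyl group is present.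
- Forward step: SmI2 (divalent samarium) should convert the bromoacetate aldehyde A1 into a samarium enolate that adds to the C3 aldehyde inside a chelated chair, giving hydroxy lactone A2 with the C3 hydroxyl trans to the C5 side chain.
- In favour: C3 is made as a carbinol on the right carbon in the ring-forming event, so no alkene has to be oxygenated later, and C5 relays directly to C3.
- Against: the aryl group is still missing. After protection of the C3 hydroxyl, an aryl metal must add to the lactone and the lactol must be reduced by Et3SiH and a Lewis acid through a para-alkoxy-stabilised oxocarbenium ion. A1 is a β-acyloxy aldehyde prone to elimination and needs a linear, protecting-group-heavy chain synthesis.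
- Comparison: on control of C3 this alternative is the better plan. On the cis C1/C5 relation the two are equal (axial hydride delivery versus chirality transfer). On step economy the chosen plan should be shorter, because one addition sets C1 and C2 and the rearrangement relays C2 to C5 while it forms the ring.

**Alternative 2:** The cut is the O–C5 ring bond together with C1–H.
- Forward step: Et3SiOTf should activate the β-lactone of keto-β-lactone A3. The C1 ketone oxygen displaces the lactone oxygen at C5 with inversion, and Et3SiH reduces the cyclic oxocarbenium ion from the axial side to give oxane acid A4.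
- In favour: ring, C1 and the cis relation arise in one operation, the C3 oxygen is already present as a silyl ether, and the invertive alkyl C–O cleavage is stereospecific.
- Against: C7 emerges as a carboxylic acid, and the 4-hydroxybenzyl group must be built from it in several steps next to the epimerisable C6. A3 needs three stereocentres and a strained ring before the key step.
- Comparison: equal on the C1/C5 relation. Better than the chosen plan in having C3 oxygenated before ring closure and in avoiding an allylic benzylic ether. Worse on step economy, since the chosen plan reaches C6 at the acid level and installs C7 with its aryl ring by one organometallic addition.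

**Alternative 3:** The cuts are C2–C3 and C3–C4, both at the carbon that will carry the C3 oxygen, masked as a dithiane.
- Forward step: silyl dithiane A5, lithiated with t-BuLi, should open aryl oxirane A6 at its CH2 terminus. A 1,4-Brook shift moves silicon to the C1 oxygen and regenerates the dithiane anion, which opens epoxide A7 to give the full chain A8.
- In favour: it is the most convergent plan, with three components and two C–C bonds in one flask. C5 and C6 come from the chiral pool. C3 arrives at the ketone level, so the axial alcohol can come from a bulky hydride on the oxan-4-one, the most dependable answer to C3. C1 need not be controlled, because ring closure at the benzylic carbon should settle on the cis ring.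
- Against: t-BuLi and a polar cosolvent are needed. The electron-rich oxirane A6 may open at the benzylic carbon. Dithiane removal needs thiophilic oxidants or mercury salts beside two electron-rich arenes. After A8 there remain desilylation, cyclisation, dithiane hydrolysis, reduction and debenzylation, plus separate syntheses of A6 and A7.
- Comparison: better on convergence and on control of C3, equal on the final cis ring. The chosen plan is expected to be better in longest linear sequence and in the number of reagents needed to set the stereocentres. This alternative would be preferred if late oxygenation of C3 in the chosen route proved unselective.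

Key step: step 4

Remark: 1 (O-benzylvanillin) is taken as a purchased material; it is also available in one operation from vanillin, benzyl bromide and K2CO3.

Remark: borane 3 is defined by its origin, (−)-α-pinene. The sense of induction is argued by analogy with simple allyl transfer from this reagent class, so the Re-face attack on 1 is an assignment to confirm on the first run.

Remark: the key-step pair 11/15 was checked against the target. Trans in 11 and cis in 15, with the absolute configurations drawn, agree with suprafacial transfer and with C1 (R) and C5 (S) of the target, so both structures are used unchanged.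

## Route

Step 1
Reactants: 1 4-(benzyloxy)-3-methoxybenzaldehyde; 2 3-(methoxymethoxy)prop-1-ene; 3 (+)-B-methoxydiisopinocampheylborane [(+)-Ipc2BOMe, from (−)-α-pinene]
Product: 7 (1S,2S)-1-[4-(benzyloxy)-3-methoxyphenyl]-2-(methoxymethoxy)but-3-en-1-ol, via allyllithium 4 (not isolated), via allylborane 5 (not isolated), via borinate 6 (not isolated)
Conditions: 2, s-BuLi, THF, −78 °C; 3, −78 °C; BF3·OEt2, −78 °C; 1, −78 °C → rt; NaOH, H2O2, 0 °C → rt
Reagents that add atoms: 3-(methoxymethoxy)prop-1-ene (2), COCOCC=C
Why: Brown (Z)-γ-alkoxyallylboration: s-BuLi removes the allylic proton next to oxygen to give the chelated (Z)-anion 4, boron is taken up at the carbon remote from oxygen, and BF3 strips methoxide to free 5. Addition to 1 runs through a chair Zimmerman–Traxler transition state with the aryl group equatorial, so the Z geometry becomes the syn C1/C2 relation, and the isopinocampheyl groups from (−)-α-pinene should direct the allyl unit to the Re face of 1, giving (1S,2S) with the free hydroxyl on C1 and the acetal on C2. Oxidative work-up cleaves borinate 6.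

Step 2
Reactants: 7; 8 bromoacetic acid
Product: 9 2-{[(1S,2S)-1-[4-(benzyloxy)-3-methoxyphenyl]-2-(methoxymethoxy)but-3-en-1-yl]oxy}acetic acid
Conditions: NaH (3 equiv), THF, 0 °C; 8, 0 °C → rt; aq. NaH2PO4 work-up
Reagents that add atoms: bromoacetic acid (8), OC(=O)CBr
Why: Williamson etherification: the sodium alkoxide of 7 displaces bromide from sodium bromoacetate, which cannot self-condense or acylate the alkoxide. Only the C1 hydroxyl is free, so the two oxygens of the syn diol stay differentiated, and the basic medium leaves the benzylic stereocentre and the acetal untouched.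

Step 3
Reactants: 9
Product: 11 (5S,6S)-5-[4-(benzyloxy)-3-methoxyphenyl]-6-ethenyl-1,4-dioxan-2-one (trans), via hydroxy acid 10 (not isolated)
Conditions: PPTS, t-BuOH, 80 °C; then PhMe, reflux, Dean–Stark
Reagents that add atoms: none
Why: Acetal solvolysis followed by lactonisation: pyridinium p-toluenesulfonate in hot tert-butanol should cleave the methoxymethyl ether of the allylic alcohol but is too weak to ionise the para-alkoxybenzylic C1–O ether, which CF3CO2H or HCl would break. The δ-hydroxy acid 10 then closes to the six-membered lactone on azeotropic removal of water. No stereocentre is touched, and the syn diol necessarily gives the trans, diequatorial ring.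

Step 4
Reactants: 11
Product: 15 (2S,6R)-6-[4-(benzyloxy)-3-methoxyphenyl]-3,6-dihydro-2H-pyran-2-carboxylic acid (cis), via lithium enolate 12 (not isolated), via silyl ketene acetal 13 (not isolated), via silyl ester 14 (not isolated)
Conditions: Me3SiCl/Et3N (premixed), THF, −78 °C; LiN(SiMe3)2, −78 °C → rt; PhMe, 90 °C; K2CO3, MeOH/H2O; citric acid to pH 4, 0 °C
Reagents that add atoms: none
Why: Ireland–Claisen rearrangement of a cyclic silyl ketene acetal, of the known type that turns 6-alkenyl-1,4-dioxan-2-ones into cis-2,6-disubstituted dihydropyrans. LiN(SiMe3)2 removes the proton between the carbonyl and the ether oxygen with Me3SiCl already present, so enolate 12 is O-silylated at once to 13 and has no lifetime for C-silylation, self-condensation or Wittig-type shifts. On warming, the ketene acetal carbon (C5) bonds to the vinyl terminus (C4) while the allylic C2–O bond breaks in a concerted [3,3] shift, which cuts the ester bond that tethered C5 to C2 and gives silyl ester 14, hydrolysed to 15 by mild base. The oxane ring is closed by C–C bond formation inside a six-centre pericyclic array, not by a displacement; because ketene acetal and alkene sit in one six-membered ring, only a boat-like transition state shaped like bicyclo[2.2.2]octane is possible, with the vinyl group axial. The new stereocentre C5 is set by suprafacial transfer from C2, whose configuration is consumed: C4 arrives on the face of the ketene acetal on which the vinyl group stands, and since C1 is untouched the carboxyl group ends cis to the aryl group. The step needs aryl and vinyl trans in 11, which the syn-selective step 1 secures and which turns the aryl group on the O–C1 bridge away from the reacting vinyl unit. It also needs the benzylic, allylic C1–O bond of 15 to survive, hence the basic hydrolysis and the buffered acidification.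

Step 5
Reactants: 15; 16 N,O-dimethylhydroxylamine hydrochloride
Product: 18 (2S,6R)-6-[4-(benzyloxy)-3-methoxyphenyl]-N-methoxy-N-methyl-3,6-dihydro-2H-pyran-2-carboxamide, via acyl imidazole 17 (not isolated)
Conditions: CDI, CH2Cl2, 0 °C → rt; then 16, rt
Reagents that add atoms: N,O-dimethylhydroxylamine hydrochloride (16), CNOC.Cl
Why: Amide formation through the acyl imidazole: carbonyldiimidazole activates the acid with loss of CO2, and the released imidazole buffers the hydrochloride of 16, so no strong acid or base meets the allylic benzylic ether. The carbonyl group on C5 is already in the favoured equatorial position of the cis ring, so brief activation should not change that centre.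

Step 6
Reactants: 18; 19 4-(benzyloxy)benzyl chloride
Product: 22 1-[(2S,6R)-6-[4-(benzyloxy)-3-methoxyphenyl]-3,6-dihydro-2H-pyran-2-yl]-2-[4-(benzyloxy)phenyl]ethan-1-one, via Grignard reagent 20 (not isolated), via magnesium hemiaminal 21 (not isolated)
Conditions: 19, Mg, THF, 0 °C; then 18, THF, −78 → 0 °C; aq. NH4Cl
Reagents that add atoms: 4-(benzyloxy)benzyl chloride (19), ClCc1ccc(OCc2ccccc2)cc1
Why: Weinreb ketone synthesis: benzylic Grignard reagent 20 adds once to the N-methoxy-N-methyl amide, and the five-membered magnesium chelate 21 holds the tetrahedral stage until aqueous NH4Cl releases ketone 22, so no tertiary alcohol should form. The C6–C7 bond is made without touching a stereocentre, and slow formation of 20 at 0 °C limits Wurtz coupling.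

Step 7
Reactants: 22
Product: 23 (1S)-1-[(2S,6R)-6-[4-(benzyloxy)-3-methoxyphenyl]-3,6-dihydro-2H-pyran-2-yl]-2-[4-(benzyloxy)phenyl]ethan-1-ol
Conditions: LiBH(s-Bu)3, THF, −78 °C; NaOH, H2O2, 0 °C
Reagents that add atoms: none
Why: Diastereoselective ketone reduction under polar Felkin–Anh control: with the bulky, weakly chelating LiBH(s-Bu)3 at −78 °C the ring C5–O bond should lie antiperiplanar to the incoming hydride, which passes the C5 hydrogen and not the ring CH2. This should give the (S)-carbinol at C6, syn to the ring oxygen as in the target; the alkene and the ethers are inert.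

Step 8
Reactants: 23
Product: 24 (1S)-1-[(1R,2S,4S,6R)-2-[4-(benzyloxy)-3-methoxyphenyl]-3,7-dioxabicyclo[4.1.0]heptan-4-yl]-2-[4-(benzyloxy)phenyl]ethan-1-ol (epoxide trans to both ring substituents)
Conditions: mCPBA, NaHCO3, CH2Cl2, 0 °C
Reagents that add atoms: 3-chloroperoxybenzoic acid (mCPBA), OOC(=O)c1cccc(Cl)c1
Why: Peracid (Prilezhaev) epoxidation of the ring alkene: in the half-chair both substituents are pseudo-equatorial, and the C1 aryl group, which leans over its own face next to C2, should send the reagent to the opposite face, placing the epoxide oxygen trans to aryl and side chain. NaHCO3 buffers the 3-chlorobenzoic acid so that neither the benzylic ether nor the new epoxide is opened.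

Step 9
Reactants: 24
Product: 25 (2R,4S,6S)-2-[4-(benzyloxy)-3-methoxyphenyl]-6-[(1S)-2-[4-(benzyloxy)phenyl]-1-hydroxyethyl]oxan-4-ol
Conditions: LiAlH4, THF, 0 °C → rt; aq. KNaC4H4O6 work-up
Reagents that add atoms: none
Why: Reductive epoxide opening under Fürst–Plattner (trans-diaxial) control, the reaction type that gives 2-deoxy sugars from conformationally fixed anhydropyranosides: with aryl and side chain equatorial, only attack of hydride on C2 from the face opposite the epoxide oxygen leads directly to a chair. The C3–O bond keeps its configuration, so the C3 hydroxyl should end axial and trans to both substituents (3S).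

Step 10
Reactants: 25
Product: 26 rhoiptelol B, (2S,4S,6R)-2-[(1S)-1-hydroxy-2-(4-hydroxyphenyl)ethyl]-6-(4-hydroxy-3-methoxyphenyl)oxan-4-ol
Conditions: H2 (1 atm), Pd/C (10% palladium on carbon), EtOAc, rt
Reagents that add atoms: none
Why: Catalytic hydrogenolysis of the two aryl benzyl ethers: these are cleaved faster than the cyclic benzylic C1–O ether, so a neutral solvent, one atmosphere of hydrogen and a stop at full conversion should free both phenols and leave the oxane intact. No stereocentre is involved.

## Compound list

1 | 4-(benzyloxy)-3-methoxybenzaldehyde | COc1cc(C=O)ccc1OCc1ccccc1 | starting material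
2 | 3-(methoxymethoxy)prop-1-ene | COCOCC=C | starting material
3 | (+)-B-methoxydiisopinocampheylborane, enantiomer from (−)-α-pinene | COB([C@H]1C[C@H]2C[C@@H]([C@@H]1C)C2(C)C)[C@H]1C[C@H]2C[C@@H]([C@@H]1C)C2(C)C | starting material
4 | [1-(methoxymethoxy)prop-2-en-1-yl]lithium, chelated (Z)-alkoxyallyl anion | [Li]C(OCOC)C=C | intermediate
5 | [(Z)-3-(methoxymethoxy)prop-2-en-1-yl]diisopinocampheylborane | COCO/C=C\CB([C@H]1C[C@H]2C[C@@H]([C@@H]1C)C2(C)C)[C@H]1C[C@H]2C[C@@H]([C@@H]1C)C2(C)C | intermediate
6 | diisopinocampheylborinic ester of 7 (boron on the C1 oxygen) | COc1cc([C@H](OB([C@H]2C[C@H]3C[C@@H]([C@@H]2C)C3(C)C)[C@H]2C[C@H]3C[C@@H]([C@@H]2C)C3(C)C)[C@@H](OCOC)C=C)ccc1OCc1ccccc1 | intermediate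
7 | (1S,2S)-1-[4-(benzyloxy)-3-methoxyphenyl]-2-(methoxymethoxy)but-3-en-1-ol | COc1cc([C@H](O)[C@@H](OCOC)C=C)ccc1OCc1ccccc1 | intermediate
8 | bromoacetic acid | OC(=O)CBr | starting material
9 | 2-{[(1S,2S)-1-[4-(benzyloxy)-3-methoxyphenyl]-2-(methoxymethoxy)but-3-en-1-yl]oxy}acetic acid | COc1cc([C@H](OCC(=O)O)[C@@H](OCOC)C=C)ccc1OCc1ccccc1 | intermediate
10 | 2-{[(1S,2S)-1-[4-(benzyloxy)-3-methoxyphenyl]-2-hydroxybut-3-en-1-yl]oxy}acetic acid | COc1cc([C@H](OCC(=O)O)[C@@H](O)C=C)ccc1OCc1ccccc1 | intermediate
11 | (5S,6S)-5-[4-(benzyloxy)-3-methoxyphenyl]-6-ethenyl-1,4-dioxan-2-one (trans) | COc1cc([C@@H]2OCC(=O)O[C@H]2C=C)ccc1OCc1ccccc1 | intermediate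
12 | lithium (5S,6S)-5-[4-(benzyloxy)-3-methoxyphenyl]-6-ethenyl-5,6-dihydro-1,4-dioxin-2-olate | COc1cc([C@@H]2OC=C(O[Li])O[C@H]2C=C)ccc1OCc1ccccc1 | intermediate
13 | {[(5S,6S)-5-[4-(benzyloxy)-3-methoxyphenyl]-6-ethenyl-5,6-dihydro-1,4-dioxin-2-yl]oxy}trimethylsilane | COc1cc([C@@H]2OC=C(O[Si](C)(C)C)O[C@H]2C=C)ccc1OCc1ccccc1 | intermediate
14 | trimethylsilyl (2S,6R)-6-[4-(benzyloxy)-3-methoxyphenyl]-3,6-dihydro-2H-pyran-2-carboxylate | COc1cc([C@H]2C=CC[C@@H](C(=O)O[Si](C)(C)C)O2)ccc1OCc1ccccc1 | intermediate
15 | (2S,6R)-6-[4-(benzyloxy)-3-methoxyphenyl]-3,6-dihydro-2H-pyran-2-carboxylic acid (cis) | COc1cc([C@H]2C=CC[C@@H](C(=O)O)O2)ccc1OCc1ccccc1 | intermediate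
16 | N,O-dimethylhydroxylamine hydrochloride | CNOC.Cl | starting material
17 | [(2S,6R)-6-[4-(benzyloxy)-3-methoxyphenyl]-3,6-dihydro-2H-pyran-2-yl](1H-imidazol-1-yl)methanone | COc1cc([C@H]2C=CC[C@@H](C(=O)n3ccnc3)O2)ccc1OCc1ccccc1 | intermediate
18 | (2S,6R)-6-[4-(benzyloxy)-3-methoxyphenyl]-N-methoxy-N-methyl-3,6-dihydro-2H-pyran-2-carboxamide | COc1cc([C@H]2C=CC[C@@H](C(=O)N(C)OC)O2)ccc1OCc1ccccc1 | intermediate
19 | 4-(benzyloxy)benzyl chloride | ClCc1ccc(OCc2ccccc2)cc1 | starting material
20 | [4-(benzyloxy)benzyl]magnesium chloride | Cl[Mg]Cc1ccc(OCc2ccccc2)cc1 | intermediate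
21 | chloromagnesium alkoxide of the N-methoxy-N-methyl hemiaminal formed from 18 and 20 (carbinolamine centre undefined) | COc1cc([C@H]2C=CC[C@@H](C(O[Mg]Cl)(Cc3ccc(OCc4ccccc4)cc3)N(C)OC)O2)ccc1OCc1ccccc1 | intermediate
22 | 1-[(2S,6R)-6-[4-(benzyloxy)-3-methoxyphenyl]-3,6-dihydro-2H-pyran-2-yl]-2-[4-(benzyloxy)phenyl]ethan-1-one | COc1cc([C@H]2C=CC[C@@H](C(=O)Cc3ccc(OCc4ccccc4)cc3)O2)ccc1OCc1ccccc1 | intermediate
23 | (1S)-1-[(2S,6R)-6-[4-(benzyloxy)-3-methoxyphenyl]-3,6-dihydro-2H-pyran-2-yl]-2-[4-(benzyloxy)phenyl]ethan-1-ol | COc1cc([C@H]2C=CC[C@@H]([C@@H](O)Cc3ccc(OCc4ccccc4)cc3)O2)ccc1OCc1ccccc1 | intermediate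
24 | (1S)-1-[(1R,2S,4S,6R)-2-[4-(benzyloxy)-3-methoxyphenyl]-3,7-dioxabicyclo[4.1.0]heptan-4-yl]-2-[4-(benzyloxy)phenyl]ethan-1-ol | COc1cc([C@H]2[C@@H]3O[C@@H]3C[C@@H]([C@@H](O)Cc3ccc(OCc4ccccc4)cc3)O2)ccc1OCc1ccccc1 | intermediate
25 | (2R,4S,6S)-2-[4-(benzyloxy)-3-methoxyphenyl]-6-[(1S)-2-[4-(benzyloxy)phenyl]-1-hydroxyethyl]oxan-4-ol | COc1cc([C@H]2C[C@H](O)C[C@@H]([C@@H](O)Cc3ccc(OCc4ccccc4)cc3)O2)ccc1OCc1ccccc1 | intermediate
26 | rhoiptelol B, (2S,4S,6R)-2-[(1S)-1-hydroxy-2-(4-hydroxyphenyl)ethyl]-6-(4-hydroxy-3-methoxyphenyl)oxan-4-ol | COc1cc([C@H]2C[C@H](O)C[C@@H]([C@@H](O)Cc3ccc(O)cc3)O2)ccc1O | target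

## Step count and risks

Total: 10 steps. Longest linear sequence: 10 steps from 1 (Grignard reagent 20 is made in the flask in step 6).

**Step 4 (key step).** The lactone enolate may be lost to C-silylation or condensation before O-silylation, or the tether-enforced boat may be slow enough that the ketene acetal decomposes. Acid in the work-up could also ionise the allylic benzylic C1–O bond of the product. Fallback, from 1 back to 15: olefination of 1 with diethyl allylphosphonate (n-BuLi, THF) should give (E)-1-[4-(benzyloxy)-3-methoxyphenyl]buta-1,3-diene F1. A hetero-Diels–Alder reaction of F1 with ethyl glyoxylate, catalysed by a bis(oxazoline) complex of Cu(OTf)2 (divalent copper), should bond the glyoxylate carbon to the unsubstituted diene terminus and, through the endo mode, give ethyl (2S,6R)-6-[4-(benzyloxy)-3-methoxyphenyl]-3,6-dihydro-2H-pyran-2-carboxylate F2. The ligand enantiomer would have to be chosen on a test run. LiOH in THF/H2O then returns to 15.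

**Step 8.** Facial selectivity may be poor, because both ring substituents are pseudo-equatorial and shield their own face only weakly, and a hydrogen bond from the C6 hydroxyl could steer the peracid to the wrong face. Fallback, from 22 to 25, bypassing 23 and 24: a Wacker oxidation of the ring alkene (PdCl2 cat., Cu(OAc)2, O2, DMA/H2O) should place the carbonyl on C3, the alkene carbon remote from the allylic ring oxygen, giving (2R,6S)-2-[4-(benzyloxy)-3-methoxyphenyl]-6-{[4-(benzyloxy)phenyl]acetyl}oxan-4-one F3. Excess LiBH(s-Bu)3 at −78 °C should then reduce both carbonyls, the ring ketone from the equatorial side (axial C3 hydroxyl) and the side-chain ketone as in step 7.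

**Step 9.** Regiocontrol may fail: C3 is electronically the easier carbon for hydride attack because it is farther from the ring oxygen, and this opposes the trans-diaxial preference for C2. Fallback, from 23 to 25: silylation (t-BuMe2SiOTf, 2,6-lutidine) gives the tert-butyldimethylsilyl ether of 23, F4. Oxymercuration–demercuration (Hg(OAc)2, THF/H2O; then NaBH4, NaOH) brings water in trans-diaxially at C3, where electronic and conformational preferences agree, to give (2R,4S,6S)-2-[4-(benzyloxy)-3-methoxyphenyl]-6-[(1S)-2-[4-(benzyloxy)phenyl]-1-[(tert-butyldimethylsilyl)oxy]ethyl]oxan-4-ol F5. Bu4NF in THF then gives 25.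

**Step 3.** Cleavage of the acetal by the weak acid may be incomplete, and forcing it with stronger acid would ionise the C1–O ether. Fallback, from 1 to 10: step 1 is run with 3-{[2-(trimethylsilyl)ethoxy]methoxy}prop-1-ene F6 in place of 2 to give (1S,2S)-1-[4-(benzyloxy)-3-methoxyphenyl]-2-{[2-(trimethylsilyl)ethoxy]methoxy}but-3-en-1-ol F7. Alkylation as in step 2 gives 2-{[(1S,2S)-1-[4-(benzyloxy)-3-methoxyphenyl]-2-{[2-(trimethylsilyl)ethoxy]methoxy}but-3-en-1-yl]oxy}acetic acid F8. Fluoride (Bu4NF, DMPU, 80 °C) fragments the silylethoxymethyl group without acid and gives 10, which is lactonised as in the second stage of step 3.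

**Step 7.** Facial selectivity may erode if lithium bridges the ring oxygen and the carbonyl, which would favour the C6 epimer. Fallback, from 22 to 23: chelation-controlled reduction with Zn(BH4)2 (Et2O, −20 °C) is used on purpose to make (1R)-1-[(2S,6R)-6-[4-(benzyloxy)-3-methoxyphenyl]-3,6-dihydro-2H-pyran-2-yl]-2-[4-(benzyloxy)phenyl]ethan-1-ol F9. Mitsunobu inversion (4-nitrobenzoic acid, PPh3, diisopropyl azodicarboxylate, THF) gives (1S)-1-[(2S,6R)-6-[4-(benzyloxy)-3-methoxyphenyl]-3,6-dihydro-2H-pyran-2-yl]-2-[4-(benzyloxy)phenyl]ethyl 4-nitrobenzoate F10, and K2CO3 in MeOH gives 23.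

## Further compounds

F1 | step 4 | (E)-1-[4-(benzyloxy)-3-methoxyphenyl]buta-1,3-diene | COc1cc(/C=C/C=C)ccc1OCc1ccccc1
F2 | step 4 | ethyl (2S,6R)-6-[4-(benzyloxy)-3-methoxyphenyl]-3,6-dihydro-2H-pyran-2-carboxylate | COc1cc([C@H]2C=CC[C@@H](C(=O)OCC)O2)ccc1OCc1ccccc1
F3 | step 8 | (2R,6S)-2-[4-(benzyloxy)-3-methoxyphenyl]-6-{[4-(benzyloxy)phenyl]acetyl}oxan-4-one | COc1cc([C@H]2CC(=O)C[C@@H](C(=O)Cc3ccc(OCc4ccccc4)cc3)O2)ccc1OCc1ccccc1
F4 | step 9 | tert-butyldimethylsilyl ether of 23 | COc1cc([C@H]2C=CC[C@@H]([C@@H](O[Si](C)(C)C(C)(C)C)Cc3ccc(OCc4ccccc4)cc3)O2)ccc1OCc1ccccc1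
F5 | step 9 | (2R,4S,6S)-2-[4-(benzyloxy)-3-methoxyphenyl]-6-[(1S)-2-[4-(benzyloxy)phenyl]-1-[(tert-butyldimethylsilyl)oxy]ethyl]oxan-4-ol | COc1cc([C@H]2C[C@H](O)C[C@@H]([C@@H](O[Si](C)(C)C(C)(C)C)Cc3ccc(OCc4ccccc4)cc3)O2)ccc1OCc1ccccc1
F6 | step 3 | 3-{[2-(trimethylsilyl)ethoxy]methoxy}prop-1-ene | C=CCOCOCC[Si](C)(C)C
F7 | step 3 | (1S,2S)-1-[4-(benzyloxy)-3-methoxyphenyl]-2-{[2-(trimethylsilyl)ethoxy]methoxy}but-3-en-1-ol | COc1cc([C@H](O)[C@@H](OCOCC[Si](C)(C)C)C=C)ccc1OCc1ccccc1
F8 | step 3 | 2-{[(1S,2S)-1-[4-(benzyloxy)-3-methoxyphenyl]-2-{[2-(trimethylsilyl)ethoxy]methoxy}but-3-en-1-yl]oxy}acetic acid | COc1cc([C@H](OCC(=O)O)[C@@H](OCOCC[Si](C)(C)C)C=C)ccc1OCc1ccccc1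
F9 | step 7 | (1R)-1-[(2S,6R)-6-[4-(benzyloxy)-3-methoxyphenyl]-3,6-dihydro-2H-pyran-2-yl]-2-[4-(benzyloxy)phenyl]ethan-1-ol | COc1cc([C@H]2C=CC[C@@H]([C@H](O)Cc3ccc(OCc4ccccc4)cc3)O2)ccc1OCc1ccccc1
F10 | step 7 | (1S)-1-[(2S,6R)-6-[4-(benzyloxy)-3-methoxyphenyl]-3,6-dihydro-2H-pyran-2-yl]-2-[4-(benzyloxy)phenyl]ethyl 4-nitrobenzoate | COc1cc([C@H]2C=CC[C@@H]([C@@H](OC(=O)c3ccc([N+](=O)[O-])cc3)Cc3ccc(OCc4ccccc4)cc3)O2)ccc1OCc1ccccc1
A1 | alternative 1 | (3S,4S)-4-(benzyloxy)-5-[4-(benzyloxy)phenyl]-1-oxopentan-3-yl 2-bromoacetate | O=CC[C@H](OC(=O)CBr)[C@@H](OCc1ccccc1)Cc1ccc(OCc2ccccc2)cc1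
A2 | alternative 1 | (4R,6S)-6-[(1S)-1-(benzyloxy)-2-[4-(benzyloxy)phenyl]ethyl]-4-hydroxyoxan-2-one (hydroxyl trans to side chain) | O=C1C[C@H](O)C[C@@H]([C@@H](OCc2ccccc2)Cc2ccc(OCc3ccccc3)cc2)O1
A3 | alternative 2 | (3R,4R)-3-(benzyloxy)-4-[(2R)-4-[4-(benzyloxy)-3-methoxyphenyl]-2-[(tert-butyldimethylsilyl)oxy]-4-oxobutyl]oxetan-2-one (trans β-lactone) | COc1cc(C(=O)C[C@H](O[Si](C)(C)C(C)(C)C)C[C@H]2OC(=O)[C@@H]2OCc2ccccc2)ccc1OCc1ccccc1
A4 | alternative 2 | (2R)-2-(benzyloxy)-2-[(2S,4S,6R)-6-[4-(benzyloxy)-3-methoxyphenyl]-4-[(tert-butyldimethylsilyl)oxy]oxan-2-yl]acetic acid | COc1cc([C@H]2C[C@H](O[Si](C)(C)C(C)(C)C)C[C@@H]([C@@H](OCc3ccccc3)C(=O)O)O2)ccc1OCc1ccccc1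
A5 | alternative 3 | tert-butyl(1,3-dithian-2-yl)dimethylsilane | CC(C)(C)[Si](C)(C)C1SCCCS1
A6 | alternative 3 | 2-[4-(benzyloxy)-3-methoxyphenyl]oxirane (either enantiomer or the racemate) | COc1cc(C2CO2)ccc1OCc1ccccc1
A7 | alternative 3 | (2S)-2-[(1S)-1-(benzyloxy)-2-[4-(benzyloxy)phenyl]ethyl]oxirane | C1O[C@@H]1[C@@H](OCc1ccccc1)Cc1ccc(OCc2ccccc2)cc1
A8 | alternative 3 | (2S,3S)-3-(benzyloxy)-4-[4-(benzyloxy)phenyl]-1-{2-[2-[4-(benzyloxy)-3-methoxyphenyl]-2-[(tert-butyldimethylsilyl)oxy]ethyl]-1,3-dithian-2-yl}butan-2-ol (C1 epimer mixture) | COc1cc(C(O[Si](C)(C)C(C)(C)C)CC2(C[C@H](O)[C@@H](OCc3ccccc3)Cc3ccc(OCc4ccccc4)cc3)SCCCS2)ccc1OCc1ccccc1
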